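## Analysis of the target

The target **24** is 8-(3,4-dimethoxyphenyl)-2,6-dimethoxynaphthalene-1,4-dione. Ring B is a 2-methoxy-1,4-quinone. Ring A is the fused benzene ring with a methoxy group on C6 and the aryl ring C on C8, peri to the C1 carbonyl.

The molecule has no stereocentre, and ring C has no ortho substituent, so the C8–aryl axis is not a stereogenic element. Any sp3 centre made on the way is a means only and is erased.

The 2-methoxyquinone is a vinylogous ester. Nucleophiles exchange its methoxy group by addition–elimination, and bases and reductants degrade it, so it should be unveiled in the last step.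

Two points make the synthesis hard. Ring A is a 1,2,3,5-tetrasubstituted benzene with methoxy and aryl meta to each other and the aryl group in a crowded peri position. In ring B the methoxy group must sit on C2, next to the carbonyl that faces the aryl group, and not on C3.

The strategy rests on one feature. The six carbons of ring A are three adjacent pairs, C8–C8a, C4a–C5 and C6–C7, and the first two pairs are joined through the chain C1–C4 of ring B. Two alkynes on one four-carbon chain plus a third, free alkyne therefore hold every carbon of rings A and B.

## Retrosynthetic reasoning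

**C4 carbonyl (24 to 23).** The quinone is traced to the naphthol **23** (8-aryl-2,6-dimethoxynaphthalen-1-ol), whose para position C4 is free. The C4–O bond is made last by para-oxidation, so the sensitive quinone appears only at the end. A plan with ketones at both C1 and C4 while C2 and C3 are still sp3 was set aside. In that arrangement the C2 methoxy group is β to the C4 carbonyl, and enolization toward C3 can expel it. The C2 oxygen would be lost, and putting it back would not be regiocontrolled.

**Aromatization of ring B (23 to 21, 20, 19).** The naphthol comes from the tetralone **21** by loss of the C4 methoxy group with a C3 hydrogen, then tautomerization. The C4 oxygen of the tetralin is thus only a leaving group, and it is a methyl ether from the start. The C1 oxygen becomes the carbonyl and is a silyl ether, so desilylation (**19** to **20**) and oxidation (**20** to **21**) touch C1 alone. In **21** the C2 methoxy group is α to the only carbonyl and cannot be eliminated.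

**Rings A and B (19 to 14 + 18).** The bonds C4a–C8a, C5–C6 and C7–C8 are cut together. This gives the 1,7-diyne **14** and methoxyacetylene **18**. No other cut places all four ring-A substituents from simple alkynes; the aryl-bearing C8 is an ordinary arylalkyne carbon and the C6 methoxy group comes with the ynol ether. The forward reaction must join the two tethered alkynes first and then take up **18** with its oxygen-bearing carbon at C5. Counted from the aryl-bearing alkyne carbon, **14** has the silyloxy group on C3 and a methoxy group on the adjacent C4, which puts the methoxy group on C2 of ring B next to C1.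

**C4–C4a (14 to 13 to 11 + 12).** The terminal alkyne is attached by adding ethynylmagnesium bromide **12** to the aldehyde **11**. O-Methylation of the carbinol **13** then gives **14**. The new centre is of no consequence.

**The two-carbon arm C3–C4 (11 to 10 to 8).** The aldehyde is the oxidation product of the primary alcohol **10**, which comes from the vinyl group of **8** by anti-Markovnikov hydration. The vinyl group is a stable carrier of C3 and C4 while C1 and C2 are being set.

**C1–C2 (8 to 7 to 3 + 4).** The bond between the carbinol carbon and the methoxy-bearing carbon is cut. This leads to the ynal **3** and a γ-methoxyallyl metal made from allyl methyl ether **4**. One step then delivers the C2 methoxy group, the C1 oxygen and the vinyl arm, with the oxygens on adjacent carbons by construction.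

**Feedstocks (3 to 1; 18 to 15).** The ynal is the formylation product of 4-ethynyl-1,2-dimethoxybenzene **1**, which brings ring C complete. Methoxyacetylene **18** is made by double elimination from the chloroacetal **15**.

## Alternatives that were turned down

**Alternative 1: ring C built by a nitroalkene Diels–Alder reaction.**
- Disconnection: ring C is opened at C1'–C2' and C5'–C6'. This gives (E)-1,2,4,6-tetramethoxy-8-(2-nitroethenyl)naphthalene A2 and 2,3-dimethoxybuta-1,3-diene A3.
- Forward: the [4+2] cycloaddition gives the trans nitrocyclohexene A1. Base-induced loss of the nitro group and dehydrogenation would give the biaryl A4 (8-aryl-1,2,4,6-tetramethoxynaphthalene), and oxidative demethylation would give **24**.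
- For: nitroalkenes react dependably with electron-rich dienes, and the symmetric diene leaves no regiochemical question. Both ring-C methoxy groups come with A3, and the quinone is released last from a robust dimethyl ether. The key step is more secure than the one chosen here.
- Against: the ring-forming step is spent on the one ring that can be bought complete. The real difficulty, the substitution pattern of ring A and a functionalized C8 peri to a methoxy group, is moved into A2, which needs a long synthesis of its own. The nitrovinyl group is twisted out of conjugation by the peri substituent and should be a sluggish dienophile. A1 needs two more redox operations beside a very oxidizable tetramethoxynaphthalene. The final demethylation of A4 must choose the C1/C4 pair over the C1/C2 pair.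
- Comparison: the chosen route builds the two difficult rings and is shorter overall.

**Alternative 2: Hauser–Kraus annulation.**
- Disconnection: ring B is opened at C1–C2 and C3–C4. This gives the sulfonylphthalide A6 (aryl group next to the lactone carbonyl) and methyl 2-methoxyacrylate A7.
- Forward: the anion of A6 adds to the β carbon of A7, the ester enolate closes onto the lactone carbonyl, and sulfinate leaves. The product is the dione ester A5.
- For: the route is convergent. The regiochemistry of ring B is fixed by the mechanism, since the lactone carbonyl becomes C1 and the methoxy-bearing carbon becomes C2. On this point it is stronger than the chosen route, where the orientation of the third alkyne is an expectation.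
- Against: A7 is a weak Michael acceptor because of its α-oxygen donor. A5 has the C2 methoxy group β to the C4 carbonyl with an enolizable C3, so the alkoxide base of the annulation can expel it. Removal of the ester recreates the same β-methoxy dione arrangement that the chosen route avoids. A6 needs a biaryl coupling next to the lactone carbonyl and a sulfone installation, and the ring closure attacks a carbonyl flanked by the aryl group.
- Comparison: the step count is similar or slightly lower. The weak point is the stability of the key product, whereas in the chosen route the methoxy group is never β to a carbonyl with sp3 neighbours.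

**Alternative 3: one-carbon ring expansion of an indanone.**
- Disconnection: C2 is taken out of ring B (bonds C1–C2 and C2–C3). This leads to the indanone A10 and its silyl enol ether A9.
- Forward: a dibromocarbene generated from a haloform and an alkoxide adds to the enol ether double bond of A9. The siloxycyclopropane opens with loss of bromide and gives the 2-bromo-1-naphthol A8. Exchange of bromine for methoxy would give **23**, and the same last oxidation would follow.
- For: the route is short and each step has close precedent. The C1 oxygen and a handle on C2 are placed by construction. It is probably stronger than the chosen route in step count and in precedent.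
- Against: A10 is itself a 1,2,3,5-tetrasubstituted benzene with the aryl group next to the carbonyl, so the regiochemical problem of ring A is moved into arene chemistry. The carbene must add to a hindered alkene under strongly basic conditions. The bromine-to-methoxy exchange is a metal-mediated substitution at a crowded carbon next to a free hydroxyl and will probably need a protecting group.
- Comparison: the chosen strategy offers both carbocycles of the naphthalene from acyclic pieces in one operation. The ring-A pattern is set by the choice of alkynes, the C2 methoxy group is present from the second step, and the C6 and C8 substituents can be varied by changing an alkyne.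

Key step: step 9

Remark on the chemistry (assumption): the target is achiral and every sp3 centre of the intermediates is erased in steps 11 and 12. Compounds 7–11, 13, 14 and 19–22 are therefore carried as racemic mixtures of diastereomers and drawn without stereodescriptors.

## Route

Step 1
Reactants: 1 4-ethynyl-1,2-dimethoxybenzene
Product: 3 3-(3,4-dimethoxyphenyl)prop-2-ynal, via lithium (3,4-dimethoxyphenyl)ethynide 2 (not isolated)
Conditions: n-BuLi, THF, −78 °C; DMF, −78 °C to rt; poured into cold aq. KH2PO4/MTBE
Reagents that add atoms: N,N-dimethylformamide, CN(C)C=O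
Why: Deprotonation of the terminal alkyne and formylation of the acetylide with DMF; the inverse quench into phosphate buffer keeps the liberated dimethylamine from adding to the ynal.

Step 2
Reactants: 3 3-(3,4-dimethoxyphenyl)prop-2-ynal; 4 allyl methyl ether
Product: 7 1-(3,4-dimethoxyphenyl)-4-methoxyhex-5-en-1-yn-3-ol (racemic, syn isomer expected to predominate), via (Z)-3-methoxyallyllithium 5 (not isolated), via diethyl[(Z)-3-methoxyallyl]aluminium 6 (not isolated)
Conditions: 4, s-BuLi, THF, −78 °C; Et2AlCl, −78 °C; then 3, −78 °C; aq. potassium sodium tartrate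
Reagents that add atoms: none
Why: Deprotonation of 4 gives the Z-configured chelated allyl anion, which aluminium captures at the terminal carbon; the γ-methoxyallylaluminium adds to the aldehyde with allylic transposition through a closed six-membered transition state, forming C1–C2 with the methoxy group on C2 (carbonyl addition of a γ-alkoxyallyl metal). The Z geometry should favour the syn isomer, but both new centres are erased later, so this selectivity does not matter.

Step 3
Reactants: 7 1-(3,4-dimethoxyphenyl)-4-methoxyhex-5-en-1-yn-3-ol
Product: 8 tert-butyl{[1-(3,4-dimethoxyphenyl)-4-methoxyhex-5-en-1-yn-3-yl]oxy}dimethylsilane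
Conditions: TBSCl, imidazole, DMF, rt
Reagents that add atoms: tert-butyldimethylsilyl chloride, C[Si](C)(Cl)C(C)(C)C
Why: Standard silylation of a secondary propargylic alcohol; the silyl ether marks the oxygen that will become the C1 carbonyl and survives every step up to step 10.

Step 4
Reactants: 8 tert-butyl{[1-(3,4-dimethoxyphenyl)-4-methoxyhex-5-en-1-yn-3-yl]oxy}dimethylsilane
Product: 10 4-(tert-butyldimethylsilyloxy)-6-(3,4-dimethoxyphenyl)-3-methoxyhex-5-yn-1-ol, via the B-alkyl-9-borabicyclo[3.3.1]nonane adduct 9 (not isolated)
Conditions: 9-BBN, THF, 0 °C to rt; then aq. NaOH, H2O2, 0 °C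
Reagents that add atoms: hydrogen peroxide, OO
Why: 9-BBN adds to a monosubstituted alkene much faster than to a hindered internal arylalkyne and places boron on the terminal carbon; alkaline peroxide then replaces boron by hydroxyl with the silyl ether intact (anti-Markovnikov hydroboration–oxidation).

Step 5
Reactants: 10 4-(tert-butyldimethylsilyloxy)-6-(3,4-dimethoxyphenyl)-3-methoxyhex-5-yn-1-ol
Product: 11 4-(tert-butyldimethylsilyloxy)-6-(3,4-dimethoxyphenyl)-3-methoxyhex-5-ynal
Conditions: Dess–Martin periodinane, NaHCO3, CH2Cl2, 0 °C to rt
Reagents that add atoms: none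
Why: Buffered Dess–Martin oxidation of a primary alcohol; the neutral conditions avoid β-elimination of the methoxy group, and the aldehyde is used without storage.

Step 6
Reactants: 11 4-(tert-butyldimethylsilyloxy)-6-(3,4-dimethoxyphenyl)-3-methoxyhex-5-ynal; 12 ethynylmagnesium bromide
Product: 13 6-(tert-butyldimethylsilyloxy)-8-(3,4-dimethoxyphenyl)-5-methoxyocta-1,7-diyn-3-ol (mixture of diastereomers)
Conditions: 12, THF, −78 °C to 0 °C; sat. aq. NH4Cl
Reagents that add atoms: none
Why: Grignard 1,2-addition to the aldehyde at low temperature is faster than enolization; the new carbinol centre forms without control, which is acceptable because it is erased in step 12.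

Step 7
Reactants: 13 6-(tert-butyldimethylsilyloxy)-8-(3,4-dimethoxyphenyl)-5-methoxyocta-1,7-diyn-3-ol
Product: 14 3-(tert-butyldimethylsilyloxy)-1-(3,4-dimethoxyphenyl)-4,6-dimethoxyocta-1,7-diyne (mixture of diastereomers)
Conditions: Me3OBF4, 1,8-bis(dimethylamino)naphthalene, CH2Cl2, 0 °C to rt
Reagents that add atoms: trimethyloxonium tetrafluoroborate, C[O+](C)C.F[B-](F)(F)F
Why: O-Methylation with an oxonium salt and a hindered amine base forms no alkoxide, so the silyl group cannot migrate and the terminal alkyne is left alone. The methyl ether is inert to the ruthenium catalyst and later serves as the C4 leaving group.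

Step 8
Reactants: 15 2-chloro-1,1-dimethoxyethane
Product: 18 methoxyethyne, via 1-chloro-2-methoxyethene 16 (not isolated), via sodium methoxyethynide 17 (not isolated)
Conditions: NaNH2 (3 equiv), liq. NH3, −40 °C; NH3 evaporated; sat. aq. NaCl, −70 °C; distilled into a −78 °C trap, kept as a cold solution in ClCH2CH2Cl
Reagents that add atoms: none
Why: Amide-induced loss of methanol and then of HCl is the known preparation of alkoxyacetylenes from chloroacetals; excess amide holds the product as its sodium acetylide until the cold quench. The volatile ynol ether is handled only as a cold, dry solution.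

Step 9
Reactants: 14 3-(tert-butyldimethylsilyloxy)-1-(3,4-dimethoxyphenyl)-4,6-dimethoxyocta-1,7-diyne; 18 methoxyethyne
Product: 19 1-(tert-butyldimethylsilyloxy)-8-(3,4-dimethoxyphenyl)-2,4,6-trimethoxy-1,2,3,4-tetrahydronaphthalene (mixture of diastereomers)
Conditions: (C5Me5)RuCl(cod) (10 mol %), 18 (4 equiv), ClCH2CH2Cl, 0 °C to rt, slow addition of 14
Reagents that add atoms: none
Why: Loss of cod (1,5-cyclooctadiene) from the divalent ruthenium precatalyst frees two sites, and oxidative cyclization of the two alkyne units of 14 forms a bicyclic ruthenacycle, which closes ring B as a six-membered ring through the C4a–C8a bond (intramolecular alkyne–alkyne coupling enforced by the four-carbon tether). Coordination and insertion of 18 at the unhindered Ru–C5 end, followed by C–C reductive elimination, form C5–C6 and C7–C8 and close ring A as a new benzene ring (formal [2+2+2] cycloaddition, driven by aromatization). The closest known reaction type is the (C5Me5)RuCl-catalysed cyclotrimerization of 1,6- and 1,7-diynes with terminal monoalkynes, and alkoxyalkynes are established partners in the cobalt- and rhodium-mediated versions. No stereocentre is created, and the three sp3 centres of the tether are spectators. The step needs cross- over homo-trimerization, which is served by slow addition of 14 to an excess of the volatile partner. It also needs the orientation that joins the methoxy-bearing carbon to C5 and the CH carbon to C8. The aryl group on C8 and the C5Me5 ligand should turn the substituted alkyne carbon toward the unsubstituted terminus C5, the meta orientation known for unsymmetrical diynes under this catalyst, and the oxygen-bearing carbon of an ynol ether is its electrophilic carbon, the one expected to accept the migrating ring carbon. The silyl and methyl ethers at the two propargylic positions are inert to the catalyst and bias the tether toward the folded conformation.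

Step 10
Reactants: 19 1-(tert-butyldimethylsilyloxy)-8-(3,4-dimethoxyphenyl)-2,4,6-trimethoxy-1,2,3,4-tetrahydronaphthalene
Product: 20 8-(3,4-dimethoxyphenyl)-2,4,6-trimethoxy-1,2,3,4-tetrahydronaphthalen-1-ol (mixture of diastereomers)
Conditions: TBAF, THF, rt to 40 °C
Reagents that add atoms: none
Why: Fluoride cleaves the one silyl ether; the benzylic and aryl methyl ethers are inert, so only the C1 oxygen is freed.

Step 11
Reactants: 20 8-(3,4-dimethoxyphenyl)-2,4,6-trimethoxy-1,2,3,4-tetrahydronaphthalen-1-ol
Product: 21 8-(3,4-dimethoxyphenyl)-2,4,6-trimethoxy-3,4-dihydronaphthalen-1(2H)-one (mixture of diastereomers)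
Conditions: Dess–Martin periodinane, NaHCO3, CH2Cl2, rt
Reagents that add atoms: none
Why: Dess–Martin oxidation of a hindered secondary benzylic alcohol. The ketone enolizes only toward C2 and has no leaving group β to the carbonyl (the C4 methoxy group is γ), so it can be isolated.

Step 12
Reactants: 21 8-(3,4-dimethoxyphenyl)-2,4,6-trimethoxy-3,4-dihydronaphthalen-1(2H)-one
Product: 23 8-(3,4-dimethoxyphenyl)-2,6-dimethoxynaphthalen-1-ol, via the 2H-naphthalen-1-one keto tautomer 22 (not isolated)
Conditions: TsOH (cat.), 4 Å MS, toluene, 80 °C, under argon
Reagents that add atoms: none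
Why: Acid ionizes the benzylic C4 methyl ether, helped by the enol form of the C1 ketone, and loss of a C3 proton followed by tautomerization gives the naphthol, with aromatization of ring B as the driving force. This is the acid-induced aromatization of a 4-oxygenated 1-tetralone to a 1-naphthol; the last two sp3 centres disappear here.

Step 13
Reactants: 23 8-(3,4-dimethoxyphenyl)-2,6-dimethoxynaphthalen-1-ol
Product: 24 8-(3,4-dimethoxyphenyl)-2,6-dimethoxynaphthalene-1,4-dione
Conditions: (KSO3)2NO, KH2PO4, acetone/H2O, 0 °C to rt
Reagents that add atoms: dipotassium nitrosodisulfonate (Fremy's salt), [K+].[K+].[O]N(S(=O)(=O)[O-])S(=O)(=O)[O-]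
Why: Teuber oxidation: hydrogen abstraction from the naphthol, coupling of a second nitroxyl radical at the free para carbon C4 and loss of imidodisulfonate install the C4 carbonyl. C2 is blocked by its methoxy group, so the para-quinone is expected, and the methoxy arenes are untouched.

## Compound list

1 | 4-ethynyl-1,2-dimethoxybenzene | C#Cc1ccc(OC)c(OC)c1 | starting material
2 | lithium (3,4-dimethoxyphenyl)ethynide | [Li]C#Cc1ccc(OC)c(OC)c1 | intermediate
3 | 3-(3,4-dimethoxyphenyl)prop-2-ynal | O=CC#Cc1ccc(OC)c(OC)c1 | intermediate
4 | allyl methyl ether (3-methoxyprop-1-ene) | C=CCOC | starting material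
5 | (Z)-3-methoxyallyllithium | CO/C=C\C[Li] | intermediate
6 | diethyl[(Z)-3-methoxyallyl]aluminium | CC[Al](CC)C/C=C\OC | intermediate
7 | 1-(3,4-dimethoxyphenyl)-4-methoxyhex-5-en-1-yn-3-ol (racemic, syn isomer expected to predominate) | C=CC(OC)C(O)C#Cc1ccc(OC)c(OC)c1 | intermediate
8 | tert-butyl{[1-(3,4-dimethoxyphenyl)-4-methoxyhex-5-en-1-yn-3-yl]oxy}dimethylsilane (racemic, as 7) | C=CC(OC)C(O[Si](C)(C)C(C)(C)C)C#Cc1ccc(OC)c(OC)c1 | intermediate
9 | 9-[4-(tert-butyldimethylsilyloxy)-6-(3,4-dimethoxyphenyl)-3-methoxyhex-5-yn-1-yl]-9-borabicyclo[3.3.1]nonane (racemic, as 7) | COC(CCB1C2CCCC1CCC2)C(O[Si](C)(C)C(C)(C)C)C#Cc1ccc(OC)c(OC)c1 | intermediate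
10 | 4-(tert-butyldimethylsilyloxy)-6-(3,4-dimethoxyphenyl)-3-methoxyhex-5-yn-1-ol (racemic, as 7) | OCCC(OC)C(O[Si](C)(C)C(C)(C)C)C#Cc1ccc(OC)c(OC)c1 | intermediate
11 | 4-(tert-butyldimethylsilyloxy)-6-(3,4-dimethoxyphenyl)-3-methoxyhex-5-ynal (racemic, as 7) | O=CCC(OC)C(O[Si](C)(C)C(C)(C)C)C#Cc1ccc(OC)c(OC)c1 | intermediate
12 | ethynylmagnesium bromide | C#C[Mg]Br | starting material
13 | 6-(tert-butyldimethylsilyloxy)-8-(3,4-dimethoxyphenyl)-5-methoxyocta-1,7-diyn-3-ol (racemic mixture of diastereomers) | C#CC(O)CC(OC)C(O[Si](C)(C)C(C)(C)C)C#Cc1ccc(OC)c(OC)c1 | intermediate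
14 | 3-(tert-butyldimethylsilyloxy)-1-(3,4-dimethoxyphenyl)-4,6-dimethoxyocta-1,7-diyne (racemic mixture of diastereomers) | C#CC(OC)CC(OC)C(O[Si](C)(C)C(C)(C)C)C#Cc1ccc(OC)c(OC)c1 | intermediate
15 | 2-chloro-1,1-dimethoxyethane (chloroacetaldehyde dimethyl acetal) | COC(CCl)OC | starting material
16 | 1-chloro-2-methoxyethene (E/Z mixture) | COC=CCl | intermediate
17 | sodium methoxyethynide | COC#C[Na] | intermediate
18 | methoxyethyne (methoxyacetylene) | COC#C | intermediate
19 | 1-(tert-butyldimethylsilyloxy)-8-(3,4-dimethoxyphenyl)-2,4,6-trimethoxy-1,2,3,4-tetrahydronaphthalene (racemic mixture of diastereomers) | COc1cc(-c2ccc(OC)c(OC)c2)c2c(c1)C(OC)CC(OC)C2O[Si](C)(C)C(C)(C)C | intermediate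
20 | 8-(3,4-dimethoxyphenyl)-2,4,6-trimethoxy-1,2,3,4-tetrahydronaphthalen-1-ol (racemic mixture of diastereomers) | COc1cc(-c2ccc(OC)c(OC)c2)c2c(c1)C(OC)CC(OC)C2O | intermediate
21 | 8-(3,4-dimethoxyphenyl)-2,4,6-trimethoxy-3,4-dihydronaphthalen-1(2H)-one (racemic mixture of diastereomers) | COc1cc(-c2ccc(OC)c(OC)c2)c2c(c1)C(OC)CC(OC)C2=O | intermediate
22 | 8-(3,4-dimethoxyphenyl)-2,6-dimethoxynaphthalen-1(2H)-one (racemic) | COc1cc(-c2ccc(OC)c(OC)c2)c2c(c1)C=CC(OC)C2=O | intermediate
23 | 8-(3,4-dimethoxyphenyl)-2,6-dimethoxynaphthalen-1-ol | COc1cc(-c2ccc(OC)c(OC)c2)c2c(O)c(OC)ccc2c1 | intermediate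
24 | 8-(3,4-dimethoxyphenyl)-2,6-dimethoxynaphthalene-1,4-dione | COC1=CC(=O)c2cc(OC)cc(-c3ccc(OC)c(OC)c3)c2C1=O | target

## Step count and least certain steps

Total step count: 13 (twelve on the main line plus the one-step preparation of 18).
Longest linear sequence: 12 steps (steps 1–7 and 9–13).

**Step 9 (key step).**
- What may go wrong: the ynol ether may insert with the reverse orientation. Its CH carbon is nucleophilic and may bond to the ring carbon C5, which would put the methoxy group on C7, ortho to the aryl group. Oligomerization of the ynol ether and slow oxidative cyclization of a 1,7-diyne would also hold the step back.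
- Fallback: it sets out from 14 and returns at 19. Diyne 14 is cyclotrimerized under the same catalyst with commercial 2-ethynyl-4,4,5,5-tetramethyl-1,3,2-dioxaborolane, a terminal alkyne for which the meta orientation is established. This gives the arylboronate 2-[5-(tert-butyldimethylsilyloxy)-4-(3,4-dimethoxyphenyl)-6,8-dimethoxy-5,6,7,8-tetrahydronaphthalen-2-yl]-4,4,5,5-tetramethyl-1,3,2-dioxaborolane F1. Oxidation of the C–B bond (NaBO3, THF/H2O) gives the phenol 5-(tert-butyldimethylsilyloxy)-4-(3,4-dimethoxyphenyl)-6,8-dimethoxy-5,6,7,8-tetrahydronaphthalen-2-ol F2, and O-methylation (MeI, K2CO3, acetone) gives 19.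

**Step 12.**
- What may go wrong: the C4 ether may ionize slowly because the ketone form withdraws electrons. The benzylic cation may also alkylate an electron-rich arene of a second molecule, and the hot acid may degrade the air-sensitive naphthol.
- Fallback: it sets out from 21 and returns at 24, keeping the C4 oxygen. Ketone 21 is converted (TMSOTf, Et3N) into the silyl enol ether [8-(3,4-dimethoxyphenyl)-2,4,6-trimethoxy-3,4-dihydronaphthalen-1-yl]oxytrimethylsilane F3. Saegusa–Ito dehydrogenation with Pd(OAc)2 in MeCN and spontaneous tautomerization give 8-(3,4-dimethoxyphenyl)-2,4,6-trimethoxynaphthalen-1-ol F4. Oxidative demethylation of this para-methoxynaphthol with PhI(OAc)2 in MeCN/H2O gives 24, and step 13 is then not needed.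

**Step 13.**
- What may go wrong: the oxidant may attack at C2 with loss of the methoxy group and give the ortho-quinone, or the naphthoxyl radical may dimerize.
- Fallback: it sets out from 23 and returns at 24. Azo coupling of 23 at C4 with diazotized 4-aminobenzenesulfonic acid (NaNO2, HCl; then aq. NaOH, 0 °C) gives 4-{[5-(3,4-dimethoxyphenyl)-4-hydroxy-3,7-dimethoxynaphthalen-1-yl]diazenyl}benzenesulfonic acid F5. Reduction with Na2S2O4 gives 4-amino-8-(3,4-dimethoxyphenyl)-2,6-dimethoxynaphthalen-1-ol F6. Oxidation with FeCl3 in aq. HCl and hydrolysis of the quinone imine give 24.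

**Step 4.**
- What may go wrong: the borane may also add to the arylalkyne, or boron may go partly to the internal alkene carbon because of the allylic methoxy group.
- Fallback: it sets out from 8 and returns at 11. Lemieux–Johnson cleavage of the vinyl group (OsO4 cat., NaIO4, 2,6-lutidine, dioxane/H2O) gives 3-(tert-butyldimethylsilyloxy)-5-(3,4-dimethoxyphenyl)-2-methoxypent-4-ynal F7. Wittig reaction with methoxymethylenetriphenylphosphorane at −78 °C gives the enol ether tert-butyl{[1-(3,4-dimethoxyphenyl)-4,6-dimethoxyhex-5-en-1-yn-3-yl]oxy}dimethylsilane F8. Brief hydrolysis (dilute HCl, THF, 0 °C) gives 11.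

## Further compounds

F1 | step 9 | 2-[5-(tert-butyldimethylsilyloxy)-4-(3,4-dimethoxyphenyl)-6,8-dimethoxy-5,6,7,8-tetrahydronaphthalen-2-yl]-4,4,5,5-tetramethyl-1,3,2-dioxaborolane (mixture of diastereomers) | COC1CC(OC)c2cc(B3OC(C)(C)C(C)(C)O3)cc(-c3ccc(OC)c(OC)c3)c2C1O[Si](C)(C)C(C)(C)C
F2 | step 9 | 5-(tert-butyldimethylsilyloxy)-4-(3,4-dimethoxyphenyl)-6,8-dimethoxy-5,6,7,8-tetrahydronaphthalen-2-ol (mixture of diastereomers) | COC1CC(OC)c2cc(O)cc(-c3ccc(OC)c(OC)c3)c2C1O[Si](C)(C)C(C)(C)C
F3 | step 12 | [8-(3,4-dimethoxyphenyl)-2,4,6-trimethoxy-3,4-dihydronaphthalen-1-yl]oxytrimethylsilane (racemic) | COC1=C(O[Si](C)(C)C)c2c(-c3ccc(OC)c(OC)c3)cc(OC)cc2C(OC)C1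
F4 | step 12 | 8-(3,4-dimethoxyphenyl)-2,4,6-trimethoxynaphthalen-1-ol | COc1cc(-c2ccc(OC)c(OC)c2)c2c(O)c(OC)cc(OC)c2c1
F5 | step 13 | 4-{[5-(3,4-dimethoxyphenyl)-4-hydroxy-3,7-dimethoxynaphthalen-1-yl]diazenyl}benzenesulfonic acid | OS(=O)(=O)c1ccc(/N=N/c2cc(OC)c(O)c3c(-c4ccc(OC)c(OC)c4)cc(OC)cc23)cc1
F6 | step 13 | 4-amino-8-(3,4-dimethoxyphenyl)-2,6-dimethoxynaphthalen-1-ol | Nc1cc(OC)c(O)c2c(-c3ccc(OC)c(OC)c3)cc(OC)cc12
F7 | step 4 | 3-(tert-butyldimethylsilyloxy)-5-(3,4-dimethoxyphenyl)-2-methoxypent-4-ynal (racemic, as 7) | O=CC(OC)C(O[Si](C)(C)C(C)(C)C)C#Cc1ccc(OC)c(OC)c1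
F8 | step 4 | tert-butyl{[1-(3,4-dimethoxyphenyl)-4,6-dimethoxyhex-5-en-1-yn-3-yl]oxy}dimethylsilane (E/Z mixture, racemic) | COC=CC(OC)C(O[Si](C)(C)C(C)(C)C)C#Cc1ccc(OC)c(OC)c1
A1 | alternative 1 | racemic trans-1,2-dimethoxy-4-nitro-5-(3,5,7,8-tetramethoxynaphthalen-1-yl)cyclohexene (relative configuration) | COC1=C(OC)C[C@@H]([N+](=O)[O-])[C@H](c2cc(OC)cc3c(OC)cc(OC)c(OC)c23)C1
A2 | alternative 1 | (E)-1,2,4,6-tetramethoxy-8-(2-nitroethenyl)naphthalene | COc1cc(/C=C/[N+](=O)[O-])c2c(OC)c(OC)cc(OC)c2c1
A3 | alternative 1 | 2,3-dimethoxybuta-1,3-diene | C=C(OC)C(OC)=C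
A4 | alternative 1 | 8-(3,4-dimethoxyphenyl)-1,2,4,6-tetramethoxynaphthalene | COc1cc(-c2ccc(OC)c(OC)c2)c2c(OC)c(OC)cc(OC)c2c1
A5 | alternative 2 | racemic methyl 8-(3,4-dimethoxyphenyl)-2,6-dimethoxy-1,4-dioxo-1,2,3,4-tetrahydronaphthalene-2-carboxylate | COC(=O)C1(OC)CC(=O)c2cc(OC)cc(-c3ccc(OC)c(OC)c3)c2C1=O
A6 | alternative 2 | racemic 7-(3,4-dimethoxyphenyl)-5-methoxy-3-(phenylsulfonyl)isobenzofuran-1(3H)-one | O=C1OC(S(=O)(=O)c2ccccc2)c2cc(OC)cc(-c3ccc(OC)c(OC)c3)c12
A7 | alternative 2 | methyl 2-methoxyacrylate | C=C(OC)C(=O)OC
A8 | alternative 3 | 2-bromo-8-(3,4-dimethoxyphenyl)-6-methoxynaphthalen-1-ol | Oc1c(Br)ccc2cc(OC)cc(-c3ccc(OC)c(OC)c3)c12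
A9 | alternative 3 | {[7-(3,4-dimethoxyphenyl)-5-methoxy-1H-inden-3-yl]oxy}trimethylsilane | COc1cc2c(c(-c3ccc(OC)c(OC)c3)c1)C(O[Si](C)(C)C)=CC2
A10 | alternative 3 | 7-(3,4-dimethoxyphenyl)-5-methoxyindan-1-one | COc1cc2c(c(-c3ccc(OC)c(OC)c3)c1)C(=O)CC2
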